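## Structural features

Phlorofucofuroeckol A is an achiral C30 polyphenol with no stereocentre. Its fused pentacyclic core joins ring A and central ring B through a 1,4-dioxin and ring B and ring C through a furan, and one 3,5-dihydroxyphenoxy ring (ring P) hangs from a1 of ring A and another from c2 of ring C. Ring B is fully differentiated: b1 and b6 carry the dioxin oxygens (to a6 and a5), b5 is bonded to carbon c6, b4 carries the furan oxygen, b2 a hydroxyl and b3 the only hydrogen. All eight hydroxyls sit on phloroglucinol-type rings, so the free compound is easily oxidised and must be unveiled last; even as ethers these rings, ring P above all, react readily with halogen and carbon electrophiles. The real difficulty is regiochemical: the dioxin must be fused to unsymmetrical ring A in one sense only (b1–O–a6 and b6–O–a5), ring B needs six different neighbours, and each ring P hangs from an oxygen flanked by two ortho substituents. The key step exploits the fact that four ring B carbons can pre-exist as two alkenes, b1=b6 as the double bond of a 1,4-benzodioxin and b5=b4 as the C-3/C-2 bond of a benzofuran; a 1-ethoxyvinyl group on b1 then supplies b2 with its oxygen and b3, and the single new bond b3–b4 completes the ring. Rings A and C share one substitution pattern (each is a 2-aryloxy-3,5-dimethoxyphenol extended at its one free ortho carbon), so both halves can come from one diaryl ether.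

## Logic of the disconnections

**25 from 24.** The nine O–alkyl bonds of 24 (eight O–CH3 and the O–CH2CH3 at b2) are cut last. The free octaphenol is the only air- and electrophile-sensitive compound of the sequence, so it is exposed once, at the end; every earlier intermediate is a neutral polyether. The forward step must cleave methyl and ethyl aryl ethers alike and leave the diaryl ether, dioxin and furan C–O bonds intact.

**24 from 22.** The b3–b4 bond is cut, the bond between the only C–H carbon of ring B and the furan carbon. This opens ring B to the triene of 22, so a hexasubstituted benzene is exchanged for a vinyl group on a heterocycle. The forward step must close at furan C-2 and must take 23 on by dehydrogenation, not by loss of ethanol, so that the b2 oxygen is kept.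

**22 from 20 and 21.** The b1–b2 carbon–carbon bond is cut, separating the two-carbon unit b2–b3 with its oxygen (21) from a dioxin that bears a leaving group on b1 (20). The acid-labile enol ether is thereby absent from all earlier steps. The forward step is a cross-coupling at a tetrasubstituted, electron-rich alkene.

**20 from 19.** The O–S bond is cut so that b1 becomes a lactone carbonyl. The leaving group then grows from an oxygen already on b1. Halogenating a dioxin C–H is avoided, because two rings P, furan C-2 and two further arene positions would compete for a halogen electrophile. The forward step must trap the enolate of an aryl lactone on oxygen before it fragments.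

**19 from 11 and 16 (through 18 and 17).** Two dioxin C–O bonds are cut, the acyl–oxygen bond b1–O(a6) and the alkyl–oxygen bond b6–O(a5). They are made in a fixed order by different reactions: b6–O–a5 first at the only free hydroxyl of 11, b1–O–a6 second after unmasking. The sense of fusion to ring A is thus set by connectivity, and the molecule is split into two halves of equal size. The forward steps need a C–O bond formation at a crowded phenol and a protecting group on a6 that comes off without reduction.

**11 from 8 (through 10 and 9).** The a5–O bond is traced back to an a5–CHO group and the acetal on a6 is removed. Because the formyl group can only enter ortho to the free a6 hydroxyl, the two neighbouring oxygens of ring A are born different. The forward step is a peracid oxidation in which the aryl group must migrate.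

**16 from 7 and 12 (through 15, 14 and 13).** The diazo group and the ester methyl are removed; the furan O–C-2 bond is then cut by viewing 14 as the ring-contraction product of 13; 13 is cut at its aryl–C-4 bond and its lactone C–O bond. A benzofuran-3-yl acetate with hydrogen at C-2 is reduced to a phenol and a four-carbon keto ester. The condensation must occur at the single free ortho carbon of 7 and not on ring P.

**8 from 7.** The aryl–CHO bond is cut. Both halves now derive from 7, which halves the effort for the diaryl ether. The forward formylation must go ortho to the hydroxyl only.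

**7 from 4 and 5 (through 6); 4 from 1 (through 3 and 2).** The crowded diaryl ether bond is cut so that the hindered ring is the nucleophile and ring P the unhindered electrophile. The phenol oxygen of 4 is traced to the formyl group of 1, and a benzyl ether keeps the second oxygen apart. The forward coupling must tolerate two ortho substituents on an oxidation-prone phenol.

## Other disconnections considered

**Alternative 1:** The cut removes the furan bonds b5–c6 and b4–O while ring B is carried as a saturated 1,3-dione.
- Forward key step: the dione A1 would be C-arylated at C-2 by the ring C iodophenol A2 under CuI and L-proline (Ullmann-type coupling of a 1,3-dicarbonyl). The phenol oxygen would then condense with one carbonyl to give the dihydrodibenzofuranone A3.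
- In favour: both furan bonds form in one thermal operation from two simple partners; the iodine fixes the ring C regiochemistry; no photochemistry is needed.
- Against: A3 has b1 and b3 as CH2, b6 as a ketone and b2 as an sp3 C–OMe stereocentre of no use. Ring B still needs oxygenation at b1 and a dehydrogenation, and the β-methoxy ketone could lose methanol on enolisation, which would aromatise ring B without its b2 oxygen. The dioxin would then have to be built with two aryl–oxygen bonds to an electron-rich ring A, with its sense still open. A2 also needs a selective iodination in the presence of ring P.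
- Comparison: on structure, the chosen plan delivers ring B aromatic with all three oxygens and the dioxin already in place, whereas A3 delivers the furan only. On mechanism, a thermal copper coupling is easier to scale than a dilute photolysis, and here the alternative is the better. On step economy it is the better as far as A3, but is expected to lose that lead in the oxidation-state changes and the dioxin construction that follow.

**Alternative 2:** The cut removes both rings P completely, three C–C bonds each.
- Forward key step: heating the bis(ethynyl ether) A4 of the pentamethyl-protected core with 3-ethoxycyclobutenone A5. A5 opens thermally, adds to each alkynyl ether by [2+2] cycloaddition, and the adducts rearrange by four-electron opening, six-electron closure and tautomerisation to the bis(3-ethoxy-5-hydroxyphenyl) ether A6.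
- In favour: no crowded diaryl ether coupling is needed; the electrophile-sensitive rings P appear only at the end; the mutual meta arrangement of OH, OEt and OAr is exactly what the benzannulation gives; the two ends react in the same way.
- Against: it presupposes the whole pentacyclic core and so leaves ring B and the sense of the dioxin unsolved. Two phenols must be carried through the core synthesis and turned into thermally fragile aryl ethynyl ethers by strong-base eliminations at hindered positions. Both annulations must succeed on one molecule.
- Comparison: on structure it addresses the periphery, the chosen plan the core. On mechanism both rely on pericyclic ring formation, thermal there and photochemical here. The alternative is the better in avoiding the hindered coupling of step 3 and in leaving more freedom for electrophilic reagents during core assembly. The endgame is equal, since A6 also needs ethyl and methyl ether cleavage. On overall step economy the chosen plan is expected to be shorter, because here the ring P building blocks are bought.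

**Alternative 3:** The cut removes the furan bonds b5–c6 and O–c1 with ring B as a quinone.
- Forward key step: under acid the symmetric aryloxyphloroglucinol A8 would add through c6 to b5 of quinone A7. After re-aromatisation the b4 hydroxyl would condense onto c1 with loss of water to give dibenzofuran A9.
- In favour: two fragments of similar size are joined in one biomimetic step. A8 is symmetric, so ring C poses no regiochemical question. A9 already contains the b6–O–a5 ether and the a6 bromide next to the b1 hydroxyl, so the sense of the dioxin is fixed by connectivity; on this point it is the equal of the chosen plan.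
- Against: the quinone offers two CH acceptor positions, b3 and b5, each beside an oxygen substituent, and its alkoxy-bearing carbons are open to addition–elimination. The hydroquinone formed can be re-oxidised by A7. The free hydroxyls of A8 and A9 must be protected again. The later dioxin closure is an Ullmann etherification at a bromide with two ortho substituents on an electron-rich ring.
- Comparison: the alternative is the better in convergence and in step count up to the dibenzofuran. It is the weaker in regiocontrol at its key step, where the chosen photocyclisation has a single productive site, and in the difficulty of the final dioxin closure, which the chosen plan replaces by an O–H insertion and a lactonisation.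

Key step: step 16

Remark on the chemistry: 17, 18, 19 and 23 each contain one stereocentre and are taken as racemates, since that carbon becomes sp2 again in steps 14 and 16; 1, 5, 12 and 21 are taken to be purchasable.

## Route

Step 1
Reactants: 1 2-hydroxy-4,6-dimethoxybenzaldehyde
Product: 2 2-(benzyloxy)-4,6-dimethoxybenzaldehyde
Conditions: BnBr, K2CO3, DMF, 60 °C
Reagents that add atoms: benzyl bromide, BrCc1ccccc1
Why: Williamson etherification of the hydrogen-bonded phenol; the benzyl ether keeps this oxygen (the future free hydroxyl of 7) apart from the oxygen that step 2 creates from the formyl group.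

Step 2
Reactants: 2 2-(benzyloxy)-4,6-dimethoxybenzaldehyde
Product: 4 2-(benzyloxy)-4,6-dimethoxyphenol, via formate ester 3 (not isolated)
Conditions: mCPBA, CH2Cl2, 0 °C to rt; then K2CO3 (cat.), MeOH, rt
Reagents that add atoms: 3-chloroperbenzoic acid, OOC(=O)c1cccc(Cl)c1
Why: Baeyer–Villiger oxidation of an electron-rich benzaldehyde (Dakin-type): the 2,4,6-trioxygenated aryl group migrates in preference to hydrogen, and the formate is removed by methanolysis.

Step 3
Reactants: 4 2-(benzyloxy)-4,6-dimethoxyphenol, 5 1-iodo-3,5-dimethoxybenzene
Product: 6 1-(benzyloxy)-2-(3,5-dimethoxyphenoxy)-3,5-dimethoxybenzene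
Conditions: CuI (10 mol%), picolinic acid (20 mol%), K3PO4, DMSO, 90 °C, argon
Reagents that add atoms: none
Why: Ullmann diaryl ether synthesis with ligand-assisted catalysis by monovalent copper, a system suited to phenols with two ortho substituents; the hindrance lies on the nucleophile while the iodide is unhindered, and the oxygen-free conditions spare the oxidation-prone phenol.

Step 4
Reactants: 6 1-(benzyloxy)-2-(3,5-dimethoxyphenoxy)-3,5-dimethoxybenzene
Product: 7 2-(3,5-dimethoxyphenoxy)-3,5-dimethoxyphenol
Conditions: H2 (1 atm), Pd/C, EtOAc/MeOH, rt
Reagents that add atoms: none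
Why: Hydrogenolysis of the benzyl aryl ether; diaryl ether and methyl ethers are inert, and the phenol set free becomes the furan oxygen in one half and the a6 oxygen in the other.

Step 5
Reactants: 7 2-(3,5-dimethoxyphenoxy)-3,5-dimethoxyphenol
Product: 8 3-(3,5-dimethoxyphenoxy)-2-hydroxy-4,6-dimethoxybenzaldehyde
Conditions: MgCl2, Et3N, (CH2O)n, MeCN, reflux
Reagents that add atoms: paraformaldehyde (as formaldehyde), C=O
Why: Magnesium-mediated ortho-formylation of a phenol: formaldehyde is delivered within the magnesium phenoxide to the only free ortho carbon, so the equally electron-rich carbon between the two methoxy groups and ring P stay untouched; a second equivalent of formaldehyde oxidises the hydroxymethyl stage.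

Step 6
Reactants: 8 3-(3,5-dimethoxyphenoxy)-2-hydroxy-4,6-dimethoxybenzaldehyde
Product: 9 3-(3,5-dimethoxyphenoxy)-4,6-dimethoxy-2-(methoxymethoxy)benzaldehyde
Conditions: MOMCl, K2CO3, DMF, 0 °C to rt
Reagents that add atoms: chloromethyl methyl ether, COCCl
Why: O-alkylation to the methoxymethyl ether, which withstands peracid, methanolysis and the rhodium carbenoid; it is later removed by acid, not by hydrogenolysis, which could also cleave the benzylic-type C–O bond made in step 12.

Step 7
Reactants: 9 3-(3,5-dimethoxyphenoxy)-4,6-dimethoxy-2-(methoxymethoxy)benzaldehyde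
Product: 11 3-(3,5-dimethoxyphenoxy)-4,6-dimethoxy-2-(methoxymethoxy)phenol, via formate ester 10 (not isolated)
Conditions: mCPBA, CH2Cl2, 0 °C; then K2CO3 (cat.), MeOH, rt
Reagents that add atoms: 3-chloroperbenzoic acid, OOC(=O)c1cccc(Cl)c1
Why: Baeyer–Villiger oxidation and methanolysis as in step 2; the formyl carbon is replaced by the a5 hydroxyl, now the only free hydroxyl beside the masked a6 oxygen, so the two catechol oxygens of ring A are differentiated.

Step 8
Reactants: 7 2-(3,5-dimethoxyphenoxy)-3,5-dimethoxyphenol, 12 ethyl 4-chloro-3-oxobutanoate
Product: 13 4-(chloromethyl)-8-(3,5-dimethoxyphenoxy)-5,7-dimethoxy-2H-chromen-2-one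
Conditions: MeSO3H, 0 °C to rt
Reagents that add atoms: none
Why: Pechmann condensation: attack of the protonated ketone at the one free carbon ortho to the hydroxyl is made irreversible by lactonisation, whereas hydroxyalkylation of ring P can only revert; methanesulfonic acid is chosen because it cannot sulfonate the electron-rich rings.

Step 9
Reactants: 13 4-(chloromethyl)-8-(3,5-dimethoxyphenoxy)-5,7-dimethoxy-2H-chromen-2-one
Product: 14 [7-(3,5-dimethoxyphenoxy)-4,6-dimethoxy-1-benzofuran-3-yl]acetic acid
Conditions: NaOH (1 M aq), reflux; then HCl (aq)
Reagents that add atoms: sodium hydroxide, [Na+].[OH-]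
Why: Base-induced ring contraction of a 4-(chloromethyl)coumarin: hydroxide opens the lactone, the phenoxide displaces chloride in a 5-exo-tet closure and the exocyclic alkene isomerises into the benzofuran, which keeps hydrogen at C-2 as the key step requires.

Step 10
Reactants: 14 [7-(3,5-dimethoxyphenoxy)-4,6-dimethoxy-1-benzofuran-3-yl]acetic acid
Product: 15 methyl [7-(3,5-dimethoxyphenoxy)-4,6-dimethoxy-1-benzofuran-3-yl]acetate
Conditions: MeOH, H2SO4 (cat.), reflux
Reagents that add atoms: methanol, CO
Why: Fischer esterification; the ester provides the α-acidity needed for diazo transfer.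

Step 11
Reactants: 15 methyl [7-(3,5-dimethoxyphenoxy)-4,6-dimethoxy-1-benzofuran-3-yl]acetate
Product: 16 methyl diazo[7-(3,5-dimethoxyphenoxy)-4,6-dimethoxy-1-benzofuran-3-yl]acetate
Conditions: p-ABSA, DBU, MeCN, 0 °C to rt
Reagents that add atoms: 4-acetamidobenzenesulfonyl azide, CC(=O)Nc1ccc(cc1)S(=O)(=O)N=[N+]=[N-]
Why: Regitz diazo transfer to an arylacetate; the α-carbon is activated without any electrophilic halogen, so the methoxylated rings are not at risk.

Step 12
Reactants: 11 3-(3,5-dimethoxyphenoxy)-4,6-dimethoxy-2-(methoxymethoxy)phenol, 16 methyl diazo[7-(3,5-dimethoxyphenoxy)-4,6-dimethoxy-1-benzofuran-3-yl]acetate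
Product: 17 methyl 2-[3-(3,5-dimethoxyphenoxy)-4,6-dimethoxy-2-(methoxymethoxy)phenoxy]-2-[7-(3,5-dimethoxyphenoxy)-4,6-dimethoxy-1-benzofuran-3-yl]acetate (racemic)
Conditions: Rh2(OAc)4 (1 mol%), CH2Cl2, rt, slow addition of 16
Reagents that add atoms: none
Why: O–H insertion of a rhodium carbenoid from an aryldiazoacetate into a phenol (oxonium ylide, then proton transfer); 11 offers a single O–H, so the b6–O–a5 bond forms in one sense only. The new stereocentre is formed without control and is erased in step 14.

Step 13
Reactants: 17 methyl 2-[3-(3,5-dimethoxyphenoxy)-4,6-dimethoxy-2-(methoxymethoxy)phenoxy]-2-[7-(3,5-dimethoxyphenoxy)-4,6-dimethoxy-1-benzofuran-3-yl]acetate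
Product: 19 8-(3,5-dimethoxyphenoxy)-3-[7-(3,5-dimethoxyphenoxy)-4,6-dimethoxy-1-benzofuran-3-yl]-5,7-dimethoxy-1,4-benzodioxin-2(3H)-one (racemic), via hydroxy ester 18 (not isolated)
Conditions: HCl (cat.), MeOH, 45 °C; then TsOH·H2O (cat.), PhMe, reflux with removal of MeOH
Reagents that add atoms: none
Why: Acid-catalysed transacetalisation removes the methoxymethyl group, its formaldehyde unit leaving as dimethoxymethane in the large excess of methanol; the freed a6 phenol is then acylated intramolecularly (lactonisation to a six-membered aryl ester), which fixes b1 as the carbon bonded to O–a6.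

Step 14
Reactants: 19 8-(3,5-dimethoxyphenoxy)-3-[7-(3,5-dimethoxyphenoxy)-4,6-dimethoxy-1-benzofuran-3-yl]-5,7-dimethoxy-1,4-benzodioxin-2(3H)-one
Product: 20 8-(3,5-dimethoxyphenoxy)-3-[7-(3,5-dimethoxyphenoxy)-4,6-dimethoxy-1-benzofuran-3-yl]-5,7-dimethoxy-1,4-benzodioxin-2-yl trifluoromethanesulfonate
Conditions: KN(SiMe3)2, PhNTf2, THF, −78 to −20 °C
Reagents that add atoms: N-phenylbis(trifluoromethanesulfonimide), O=S(=O)(N(c1ccccc1)S(=O)(=O)C(F)(F)F)C(F)(F)F
Why: Formation of a lactone-derived enol triflate (ketene acetal triflate): the α-aryl, α-aryloxy proton is removed and the enolate oxygen is sulfonylated, with base added to lactone and triflating agent together so that trapping outruns ring-opening of the enolate. The leaving group is thus placed on b1 without any halogenation, and the stereocentre of 19 disappears.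

Step 15
Reactants: 20 8-(3,5-dimethoxyphenoxy)-3-[7-(3,5-dimethoxyphenoxy)-4,6-dimethoxy-1-benzofuran-3-yl]-5,7-dimethoxy-1,4-benzodioxin-2-yl trifluoromethanesulfonate, 21 tributyl(1-ethoxyvinyl)stannane
Product: 22 5-(3,5-dimethoxyphenoxy)-2-[7-(3,5-dimethoxyphenoxy)-4,6-dimethoxy-1-benzofuran-3-yl]-3-(1-ethoxyethenyl)-6,8-dimethoxy-1,4-benzodioxin
Conditions: Pd(PPh3)4 (5 mol%), LiCl, CuI (10 mol%), THF, 60 °C; purification on Et3N-treated silica
Reagents that add atoms: none
Why: Stille coupling of an enol triflate with an α-alkoxyvinylstannane on zerovalent palladium; LiCl assists the triflate pathway and CuI speeds transmetalation at the hindered, tetrasubstituted alkene. Basic handling protects the acid-labile enol ether of 22.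

Step 16
Reactants: 22 5-(3,5-dimethoxyphenoxy)-2-[7-(3,5-dimethoxyphenoxy)-4,6-dimethoxy-1-benzofuran-3-yl]-3-(1-ethoxyethenyl)-6,8-dimethoxy-1,4-benzodioxin
Product: 24 protected target (phlorofucofuroeckol A with an ethyl ether on the ring B hydroxyl at b2 and methyl ethers on the other eight hydroxyls), via dihydro intermediate 23 (not isolated)
Conditions: hν (medium-pressure Hg lamp, Pyrex, λ > 290 nm), I2 (1.1 equiv), methyloxirane (50 equiv), PhMe (degassed, ca. 1 mM), rt
Reagents that add atoms: none
Why: Mallory-type oxidative photocyclisation of a 1-aryl-1,3-diene. Excitation brings the s-cis hexatriene CH2=C(OEt)–C(b1)=C(b6)–C-3=C-2 to a conrotatory six-electron electrocyclisation that forms the b3–b4 σ bond and with it six-membered ring B, the new bond joining the two triene termini. The dihydro compound 23 has sp3 carbons b3 (CH2) and b4 (CH–O); iodine removes these two hydrogens, and methyloxirane traps the HI so that neither the enol ether of 22 nor the product ethers meet acid. No stereocentre survives, because the transient b4 centre of racemic 23 is flattened on aromatisation. The step needs three selectivities. Geometric: the central double bond is held cis inside the dioxin ring, so no E/Z isomerisation has to precede closure. Regiochemical: the other neighbour of furan C-3, the ring-fusion carbon C-3a, would also close a six-membered ring, but it carries no hydrogen and closure there would break the benzene ring of ring C, so that path can only revert, whereas closure at C-2 leads on to an arene. Chemoselective: aromatisation must occur by dehydrogenation and not by hydrogen shift and loss of ethanol, which a full equivalent of iodine in dilute, degassed solution is meant to secure.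

Step 17
Reactants: 24 protected target (ethyl ether at b2, methyl ethers elsewhere)
Product: 25 phlorofucofuroeckol A
Conditions: BBr3 (excess), CH2Cl2, −78 °C to rt; then H2O, 0 °C, under argon
Reagents that add atoms: none
Why: Lewis-acid ether cleavage: boron coordinates each alkyl aryl ether oxygen and bromide removes the methyl or ethyl group by SN2, whereas the diaryl ether, dioxin and furan C–O bonds, which join two sp2 carbons, are not cleaved; work-up under argon protects the octaphenol.

## Compound list

1 | 2-hydroxy-4,6-dimethoxybenzaldehyde | O=Cc1c(O)cc(OC)cc1OC | starting material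
2 | 2-(benzyloxy)-4,6-dimethoxybenzaldehyde | O=Cc1c(OCc2ccccc2)cc(OC)cc1OC | intermediate
3 | 2-(benzyloxy)-4,6-dimethoxyphenyl formate | O=COc1c(OCc2ccccc2)cc(OC)cc1OC | intermediate (not isolated)
4 | 2-(benzyloxy)-4,6-dimethoxyphenol | Oc1c(OCc2ccccc2)cc(OC)cc1OC | intermediate
5 | 1-iodo-3,5-dimethoxybenzene | COc1cc(I)cc(OC)c1 | starting material
6 | 1-(benzyloxy)-2-(3,5-dimethoxyphenoxy)-3,5-dimethoxybenzene | COc1cc(OC)cc(Oc2c(OCc3ccccc3)cc(OC)cc2OC)c1 | intermediate
7 | 2-(3,5-dimethoxyphenoxy)-3,5-dimethoxyphenol | COc1cc(OC)cc(Oc2c(O)cc(OC)cc2OC)c1 | intermediate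
8 | 3-(3,5-dimethoxyphenoxy)-2-hydroxy-4,6-dimethoxybenzaldehyde | O=Cc1c(O)c(Oc2cc(OC)cc(OC)c2)c(OC)cc1OC | intermediate
9 | 3-(3,5-dimethoxyphenoxy)-4,6-dimethoxy-2-(methoxymethoxy)benzaldehyde | O=Cc1c(OCOC)c(Oc2cc(OC)cc(OC)c2)c(OC)cc1OC | intermediate
10 | 3-(3,5-dimethoxyphenoxy)-4,6-dimethoxy-2-(methoxymethoxy)phenyl formate | O=COc1c(OCOC)c(Oc2cc(OC)cc(OC)c2)c(OC)cc1OC | intermediate (not isolated)
11 | 3-(3,5-dimethoxyphenoxy)-4,6-dimethoxy-2-(methoxymethoxy)phenol | Oc1c(OCOC)c(Oc2cc(OC)cc(OC)c2)c(OC)cc1OC | intermediate
12 | ethyl 4-chloro-3-oxobutanoate | CCOC(=O)CC(=O)CCl | starting material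
13 | 4-(chloromethyl)-8-(3,5-dimethoxyphenoxy)-5,7-dimethoxy-2H-chromen-2-one | ClCC1=CC(=O)Oc2c(Oc3cc(OC)cc(OC)c3)c(OC)cc(OC)c12 | intermediate
14 | [7-(3,5-dimethoxyphenoxy)-4,6-dimethoxy-1-benzofuran-3-yl]acetic acid | OC(=O)Cc1coc2c(Oc3cc(OC)cc(OC)c3)c(OC)cc(OC)c12 | intermediate
15 | methyl [7-(3,5-dimethoxyphenoxy)-4,6-dimethoxy-1-benzofuran-3-yl]acetate | COC(=O)Cc1coc2c(Oc3cc(OC)cc(OC)c3)c(OC)cc(OC)c12 | intermediate
16 | methyl diazo[7-(3,5-dimethoxyphenoxy)-4,6-dimethoxy-1-benzofuran-3-yl]acetate | COC(=O)C(=[N+]=[N-])c1coc2c(Oc3cc(OC)cc(OC)c3)c(OC)cc(OC)c12 | intermediate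
17 | methyl 2-[3-(3,5-dimethoxyphenoxy)-4,6-dimethoxy-2-(methoxymethoxy)phenoxy]-2-[7-(3,5-dimethoxyphenoxy)-4,6-dimethoxy-1-benzofuran-3-yl]acetate (racemic) | COC(=O)C(Oc1c(OCOC)c(Oc2cc(OC)cc(OC)c2)c(OC)cc1OC)c1coc2c(Oc3cc(OC)cc(OC)c3)c(OC)cc(OC)c12 | intermediate
18 | methyl 2-[3-(3,5-dimethoxyphenoxy)-2-hydroxy-4,6-dimethoxyphenoxy]-2-[7-(3,5-dimethoxyphenoxy)-4,6-dimethoxy-1-benzofuran-3-yl]acetate (racemic) | COC(=O)C(Oc1c(O)c(Oc2cc(OC)cc(OC)c2)c(OC)cc1OC)c1coc2c(Oc3cc(OC)cc(OC)c3)c(OC)cc(OC)c12 | intermediate (not isolated)
19 | 8-(3,5-dimethoxyphenoxy)-3-[7-(3,5-dimethoxyphenoxy)-4,6-dimethoxy-1-benzofuran-3-yl]-5,7-dimethoxy-1,4-benzodioxin-2(3H)-one (racemic) | O=C1Oc2c(Oc3cc(OC)cc(OC)c3)c(OC)cc(OC)c2OC1c1coc2c(Oc3cc(OC)cc(OC)c3)c(OC)cc(OC)c12 | intermediate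
20 | 8-(3,5-dimethoxyphenoxy)-3-[7-(3,5-dimethoxyphenoxy)-4,6-dimethoxy-1-benzofuran-3-yl]-5,7-dimethoxy-1,4-benzodioxin-2-yl trifluoromethanesulfonate | O=S(=O)(OC1=C(c2coc3c(Oc4cc(OC)cc(OC)c4)c(OC)cc(OC)c23)Oc2c(OC)cc(OC)c(Oc3cc(OC)cc(OC)c3)c2O1)C(F)(F)F | intermediate
21 | tributyl(1-ethoxyvinyl)stannane | CCCC[Sn](CCCC)(CCCC)C(=C)OCC | starting material
22 | 5-(3,5-dimethoxyphenoxy)-2-[7-(3,5-dimethoxyphenoxy)-4,6-dimethoxy-1-benzofuran-3-yl]-3-(1-ethoxyethenyl)-6,8-dimethoxy-1,4-benzodioxin | C=C(OCC)C1=C(c2coc3c(Oc4cc(OC)cc(OC)c4)c(OC)cc(OC)c23)Oc2c(OC)cc(OC)c(Oc3cc(OC)cc(OC)c3)c2O1 | intermediate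
23 | dihydro intermediate: ring B closed, b3 as CH2 and b4 as sp3 CH bearing the furan oxygen, double bonds b1=b2 and b5=b6 (racemic) | CCOC1=C2Oc3c(Oc4cc(OC)cc(OC)c4)c(OC)cc(OC)c3OC2=C2c3c(OC)cc(OC)c(Oc4cc(OC)cc(OC)c4)c3OC2C1 | intermediate (not isolated)
24 | protected target: phlorofucofuroeckol A with an ethyl ether at b2 and methyl ethers on the other eight hydroxyls | CCOc1cc2oc3c(Oc4cc(OC)cc(OC)c4)c(OC)cc(OC)c3c2c2Oc3c(OC)cc(OC)c(Oc4cc(OC)cc(OC)c4)c3Oc12 | intermediate
25 | phlorofucofuroeckol A | Oc1cc(O)cc(Oc2c(O)cc(O)c3c2Oc2c(O)cc4oc5c(Oc6cc(O)cc(O)c6)c(O)cc(O)c5c4c2O3)c1 | target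

## Step count and risks

Total step count: 17. Longest linear sequence: 14 steps (1 to 4, 8 to 11, 12 to 17).

Steps least certain to work:

**Step 16 (key step).** What may go wrong: aromatisation of 23 by hydrogen shift and loss of ethanol in place of dehydrogenation, hydrolysis of the enol ether by traces of HI before closure, or inefficient closure because the 4-methoxy group twists the benzofuran out of the diene plane. Fallback, a polar closure of the same bond: starting from 22, N-bromosuccinimide in wet THF at 0 °C would turn the enol ether into the bromomethyl ketone F1. Silver-assisted intramolecular Friedel–Crafts alkylation of furan C-2 (AgOSO2CF3, 2,6-di-tert-butylpyridine, CH2Cl2) would close ring B as a ketone that tautomerises at once to the ring B phenol F2. F2 would be treated with BBr3 as in step 17 and rejoins the route at 25.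

**Step 14.** What may go wrong: ring-opening of the lactone enolate to a ketene phenoxide before O-sulfonylation, and hydrolysis of the triflate during isolation. Fallback, carbonyl addition in place of enolate trapping and cross-coupling: starting from 19, 1-ethoxyvinyllithium (from ethyl vinyl ether and t-BuLi) transmetalated with CeCl3 at −78 °C would add to the lactone carbonyl, the low basicity of the cerium reagent limiting enolisation, to give the lactol F3. Dehydration with MsCl and Et3N would lead to 22, where the route is rejoined without 20 and step 15.

**Step 12.** What may go wrong: diversion of the carbenoid to ylides with the many ether oxygens or to attack on the electron-rich rings, and slow insertion at the crowded phenol. Fallback, an SN2 etherification: starting from 15, LiN(SiMe3)2 and then CBr4 in THF at −78 °C would give the α-bromo ester F4. The phenoxide of 11 (K2CO3, DMF) would displace bromide, and the route is rejoined at 17.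

**Step 3.** What may go wrong: slow coupling at the phenoxide with two ortho substituents and oxidative degradation of the phenol. Fallback, a metal-free arylation: starting from 5, oxidation with mCPBA and TsOH·H2O followed by capture with 1,3,5-trimethoxybenzene would give the iodonium tosylate F5. The potassium phenoxide of 4 (t-BuOK, THF, rt) would be arylated by ligand coupling on trivalent iodine, the less electron-rich 3,5-dimethoxyphenyl group being the one transferred, and the route is rejoined at 6.

**Step 17.** What may go wrong: incomplete cleavage at the ethyl ether or at the most crowded methyl ethers, and degradation of the electron-rich polyphenol by HBr or air during work-up. Fallback, nucleophilic in place of Lewis-acid dealkylation: starting from 24, excess NaSEt in DMF at 140 °C under argon would remove the alkyl groups by SN2 in basic medium, and acidification would give 25 directly; no new compound is made on this way (F0).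

## Further compounds

F1 | step 16 | 2-bromo-1-{8-(3,5-dimethoxyphenoxy)-3-[7-(3,5-dimethoxyphenoxy)-4,6-dimethoxy-1-benzofuran-3-yl]-5,7-dimethoxy-1,4-benzodioxin-2-yl}ethanone | O=C(CBr)C1=C(c2coc3c(Oc4cc(OC)cc(OC)c4)c(OC)cc(OC)c23)Oc2c(OC)cc(OC)c(Oc3cc(OC)cc(OC)c3)c2O1
F2 | step 16 | octamethyl ether of phlorofucofuroeckol A with the ring B hydroxyl (b2) free | Oc1cc2oc3c(Oc4cc(OC)cc(OC)c4)c(OC)cc(OC)c3c2c2Oc3c(OC)cc(OC)c(Oc4cc(OC)cc(OC)c4)c3Oc12
F3 | step 14 | 8-(3,5-dimethoxyphenoxy)-3-[7-(3,5-dimethoxyphenoxy)-4,6-dimethoxy-1-benzofuran-3-yl]-2-(1-ethoxyethenyl)-5,7-dimethoxy-2,3-dihydro-1,4-benzodioxin-2-ol (racemic, mixture of diastereomers) | C=C(OCC)C1(O)Oc2c(Oc3cc(OC)cc(OC)c3)c(OC)cc(OC)c2OC1c1coc2c(Oc3cc(OC)cc(OC)c3)c(OC)cc(OC)c12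
F4 | step 12 | methyl bromo[7-(3,5-dimethoxyphenoxy)-4,6-dimethoxy-1-benzofuran-3-yl]acetate (racemic) | COC(=O)C(Br)c1coc2c(Oc3cc(OC)cc(OC)c3)c(OC)cc(OC)c12
F5 | step 3 | (3,5-dimethoxyphenyl)(2,4,6-trimethoxyphenyl)iodonium 4-methylbenzenesulfonate | COc1cc(OC)cc([I+]c2c(OC)cc(OC)cc2OC)c1.Cc1ccc(cc1)S([O-])(=O)=O
F0 | step 17 | none | none
A1 | alternative 1 | 5-methoxycyclohexane-1,3-dione | COC1CC(=O)CC(=O)C1
A2 | alternative 1 | 2-(3,5-dimethoxyphenoxy)-6-iodo-3,5-dimethoxyphenol | Oc1c(I)c(OC)cc(OC)c1Oc1cc(OC)cc(OC)c1
A3 | alternative 1 | 6-(3,5-dimethoxyphenoxy)-3,7,9-trimethoxy-3,4-dihydrodibenzofuran-1(2H)-one (racemic, one enantiomer drawn) | CO[C@H]1CC(=O)c2c(C1)oc1c(Oc3cc(OC)cc(OC)c3)c(OC)cc(OC)c21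
A4 | alternative 2 | pentacyclic core with ethynyloxy groups at a1 and c2 and methyl ethers at a2, a4, b2, c3 and c5 | C#COc1c(OC)cc(OC)c2c1Oc1c(OC)cc3oc4c(OC#C)c(OC)cc(OC)c4c3c1O2
A5 | alternative 2 | 3-ethoxycyclobut-2-en-1-one | CCOC1=CC(=O)C1
A6 | alternative 2 | protected target with one free hydroxyl and one ethoxy group on each ring P and methyl ethers on the core | CCOc1cc(O)cc(Oc2c(OC)cc(OC)c3c2Oc2c(OC)cc4oc5c(Oc6cc(O)cc(OCC)c6)c(OC)cc(OC)c5c4c2O3)c1
A7 | alternative 3 | 2-[2-bromo-3-(3,5-dimethoxyphenoxy)-4,6-dimethoxyphenoxy]-6-methoxy-1,4-benzoquinone | COC1=CC(=O)C=C(Oc2c(OC)cc(OC)c(Oc3cc(OC)cc(OC)c3)c2Br)C1=O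
A8 | alternative 3 | 2-(3,5-dimethoxyphenoxy)benzene-1,3,5-triol | Oc1cc(O)c(Oc2cc(OC)cc(OC)c2)c(O)c1
A9 | alternative 3 | dibenzofuran with free b1, c3 and c5 hydroxyls, methoxy at b2, ring P at c2 and the brominated ring A aryl ether at b6 | COc1cc2oc3c(Oc4cc(OC)cc(OC)c4)c(O)cc(O)c3c2c(Oc2c(OC)cc(OC)c(Oc3cc(OC)cc(OC)c3)c2Br)c1O
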